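**Assumptions.** The structure carries no descriptor for the biaryl axis, so the axis is formed without control and the target is taken as the racemate. (Triisopropylsilyloxy)acetylene (13) is taken as a purchased specialty reagent.

## Structural features

The target is an unsymmetrical biflavone. Unit 1 is a 5,7-dihydroxy-2-(4-methoxyphenyl)chromen-4-one and unit 2 is apigenin, and C8 of ring A of unit 1 is bonded to C6 of ring A of unit 2. Each unit is a benzo ring A fused through C4a–C8a to a 4-pyranone ring C that carries an aryl ring B at C2. There is no stereocentre, so no neighbouring stereocentres have to be related. The only stereochemical element is the biaryl axis, flanked by four ortho oxygens (O1 and O7 of unit 1, O5 and O7 of unit 2).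

The fragile parts are these:
- The two pyranones are opened by hydroxide, amide bases and hard nucleophiles.
- The 6-aryl-5,7-dihydroxy array of unit 2 can isomerize to the 8-aryl isomer in hot strong acid by ring opening and reclosure (Wessely–Moser rearrangement).
- The single methyl ether must outlive the release of four phenols, which excludes methyl ethers as protecting groups.

The real difficulty is the tetra-ortho-substituted bond between two electron-rich rings, together with the need to tell C6 from C8 in each unit. The key step exploits ring A of unit 1. Its hydroxyl at C5, hydrogen at C6, oxygen at C7 and unit 2 aryl group at C8 sit on the C4a–C8a bond exactly as a ketene/oxygenated-alkyne benzannulation places them on the C2=C3 bond of a 2,6-disubstituted 4-pyranone. That ring can therefore be grown around the biaryl bond instead of the bond being forged between two finished rings.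

## Logic of the disconnections

19 back to 18 and 17. The three O–CH2Ph bonds of unit 2 and then the O–Si bond at O7 of unit 1 are cut. Benzyl is chosen because hydrogenolysis leaves the methyl ether alone, and the silyl group is what the alkyne partner brings in. The demand is that both removals run under neutral or buffered conditions, so that neither the pyranones nor the 6-aryl/8-aryl connectivity is disturbed.

17 back to 12 and 13. Ring A of unit 1 is cut at C5–C6, C7–C8 and C4a–C5, and C8a is returned from C8 to the carbon that becomes C5. This removes a whole benzene ring and turns the hindered biaryl bond into an aryl–C(sp3)-type bond of an open-chain diazoketone. The demand is that 12, on loss of N2, rearranges, adds 13 in the right orientation and closes onto the pyranone C–H carbon.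

12 back to 11. The C=N2 unit is removed. The methylene of 11 is flanked by a carbonyl group and an aryl ring, so direct diazo transfer is enough and no activating group has to be added and removed.

11 back to 6 and 10. The bond between the methylene carbon and C6 of unit 2 is cut. This separates the two halves of the molecule at a C(sp2)–C(sp3) bond, which is far less hindered to make than the biaryl bond. The demand is an enolate arylation that tolerates a di-ortho-substituted iodide and a base-sensitive acyl pyranone.

10 back to 9, 8 and 7. The O5 benzyl ether, the C6–I bond and the O7/O4' benzyl ethers are cut in that order. The order matters: the free, chelated 5-hydroxyl of 8 directs iodination to C6, whereas a 5-alkoxy group would send it to C8. All three oxygens end as benzyl ethers, so that both carbons ortho to the later ketene are blocked.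

6 back to 4, then to 1 and 2. The acetyl methyl group is cut from the ester carbon of 4 (through amide 5). The pyranone of 4 is opened at O1–C2 to triketo ester 3, which is cut between C3 and C2 of the chain into 1 and 2. Both starting materials are cheap, and the aryl group and the carbonyl handle are fixed at C6 and C2 of the pyranone from the start.

## Other disconnections considered

Alternative 1: The cut goes through C2–C3 of both pyranones, with O1–C2 of each to follow.
- Forward step: the biaryl diacetophenone bis(aroyl ester) A1 has a 4-methoxybenzoate on the unit 1 ring and a 4-benzyloxybenzoate on the unit 2 ring, each ortho to an acetyl group. KOH in pyridine lets each acetyl enolate attack the ester on its own ring (double Baker–Venkataraman transfer) to give the bis(1,3-diketone) A2. Two acid-mediated cyclodehydrations and one hydrogenolysis would finish the synthesis.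
- In favour: this is the best-established way to a flavone, both heterocycles arise in parallel, and the ring B groups cannot be confused as long as the acyl shift stays intramolecular. The endgame needs one deprotection where the chosen plan needs two. On precedent and on the endgame the alternative is the better plan.
- Against: A1 already contains the tetra-ortho-substituted biaryl bond, so the hardest bond is moved into the preparation of A1. Two phloroacetophenone-type rings with six oxygens in three protection states would have to be coupled, and one aroyl ester placed on the phenol wedged between an acetyl group and the biaryl bond. Any intermolecular acyl exchange under KOH would mix the two aroyl groups, and the acidic closure of A2 invites the Wessely–Moser isomerization.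
- Comparison: structurally it is less apt, because it builds the two pyranones, which are the easy part, and leaves the axis to a coupling. Mechanistically it is safer, resting on known steps only, whereas the chosen plan rests on one untested cascade. In step count it is expected to be longer, since A1 needs separate routes to two differentiated acetophenones and their union.

Alternative 2: The cut goes through C7–C8 and C5–C6 of unit 2, so that ring A of unit 2 is the ring that is built.
- Forward step: pyranone ester A3 and flavone-8-acetate A4 are treated with excess LiN(iPr)2. The anion of the 2-methyl group of A3 attacks the ester of A4 (C7–C8), the doubly activated methylene so formed attacks the ester at C3 of the pyranone (C5–C6), and aromatization gives A5 with O5 and O7 of unit 2 already free.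
- In favour: like the chosen plan it grows an arene around the future axis and avoids a hindered biaryl coupling; on this central point the two plans are equal. A5 needs a single hydrogenolysis, so the alternative is better in the endgame.
- Against: the methylene of A4 is at least as acidic as the methyl group of A3, so the base may turn the electrophile into an unreactive enolate. The ester carbonyl of A4 is shielded by a di-ortho-substituted aryl group. Both pyranones face an amide base and carbanions. A4 needs a carbon substituent at C8 of a protected 4'-methoxyflavone, which should cost about as much as 11 does.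
- Comparison: in structure the two plans are equivalent in concept. In mechanism neither has close precedent on this substrate class, but the chosen cascade runs without base, which suits the pyranones better. In step count the two are expected to be close, with a small advantage to the alternative at the end.

Alternative 3: The cut goes through C4a–C4, C4–C3 and O1–C2 of unit 2; only its pyranone is disconnected.
- Forward step: ortho-iodophenol A6 (unit 1 as its 5,7-dibenzyl ether, carrying at C8 a 2,6-bis(benzyloxy)-4-hydroxy-3-iodophenyl group), carbon monoxide and 1-(benzyloxy)-4-ethynylbenzene A7 are combined under PdCl2(PPh3)2 and Et2NH. Carbonylative Sonogashira coupling gives an aryl alkynyl ketone, and amine-assisted 6-endo closure of the phenol gives the penta-O-benzyl ether A8.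
- In favour: the reaction type is known for flavones, forms three bonds and a ring in one operation, and comes late and convergently. A8 needs one hydrogenolysis. On precedent of the key step and on the endgame the alternative is the better plan.
- Against: A6 already contains the biaryl bond, so the main problem is untouched. The iodine of A6 lies between a benzyloxy and a hydroxyl group next to the biaryl bond, which should slow oxidative addition and CO insertion. 5-exo closure to an aurone and coupling without CO are competing channels. Carbon monoxide under pressure is needed.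
- Comparison: structurally it addresses the easy ring. Mechanistically its key step is the safer one. In step count it is expected to be longer, because A6 demands the hindered coupling and a regiochemically defined iodination of a phloroglucinol ring.

Key step: step 8

## Route

Step 1
Reactants: 1 1-(4-methoxyphenyl)butane-1,3-dione; 2 diethyl oxalate
Product: 4 ethyl 6-(4-methoxyphenyl)-4-oxo-4H-pyran-2-carboxylate, via triketo ester 3 (not isolated)
Conditions: NaOEt, EtOH, 0 °C → rt; then anhydrous HCl in EtOH, reflux
Reagents that add atoms: none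
Why: Claisen condensation at the terminal methyl group, driven by the doubly enolized triketo ester, then acid-catalysed cyclodehydration of the 1,3,5-tricarbonyl chain (the chelidonic acid type of pyranone synthesis); anhydrous acid keeps the ethyl ester.

Step 2
Reactants: 4 ethyl 6-(4-methoxyphenyl)-4-oxo-4H-pyran-2-carboxylate
Product: 6 2-acetyl-6-(4-methoxyphenyl)-4H-pyran-4-one, via Weinreb amide 5 (not isolated)
Conditions: MeNHOMe·HCl, iPrMgCl, THF, −20 °C; then MeMgBr, −40 → 0 °C; aq. NH4Cl
Reagents that add atoms: N,O-dimethylhydroxylamine hydrochloride, CNOC.Cl (atoms retained only in 5); methylmagnesium bromide, C[Mg]Br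
Why: One-pot Weinreb ketone synthesis: the magnesium amide converts the activated ester into the N-methoxy-N-methylamide, whose chelated tetrahedral adduct with MeMgBr stops at the ketone stage. The low temperature should keep the Grignard reagent away from the vinylogous-ester carbonyl of the pyranone.

Step 3
Reactants: 7 apigenin
Product: 8 7-(benzyloxy)-2-[4-(benzyloxy)phenyl]-5-hydroxy-4H-chromen-4-one
Conditions: BnBr (2.2 equiv), K2CO3, DMF, rt
Reagents that add atoms: benzyl bromide, BrCc1ccccc1
Why: Williamson etherification; the 5-hydroxyl is hydrogen-bonded to the C4 carbonyl and is the least nucleophilic phenol, so the 7- and 4'-hydroxyls should be alkylated selectively under mild carbonate conditions.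

Step 4
Reactants: 8 7-(benzyloxy)-2-[4-(benzyloxy)phenyl]-5-hydroxy-4H-chromen-4-one
Product: 9 7-(benzyloxy)-2-[4-(benzyloxy)phenyl]-5-hydroxy-6-iodo-4H-chromen-4-one
Conditions: BnMe3N·ICl2, CaCO3, CH2Cl2/MeOH, rt
Reagents that add atoms: benzyltrimethylammonium dichloroiodate, C[N+](C)(C)Cc1ccccc1.Cl[I-]Cl
Why: Electrophilic aromatic iodination; with a free chelated 5-hydroxyl and an alkylated 7-oxygen this reagent is known to attack C6 of 5,7-dioxygenated flavones and not C8, and CaCO3 takes up the HCl.

Step 5
Reactants: 9 7-(benzyloxy)-2-[4-(benzyloxy)phenyl]-5-hydroxy-6-iodo-4H-chromen-4-one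
Product: 10 5,7-bis(benzyloxy)-2-[4-(benzyloxy)phenyl]-6-iodo-4H-chromen-4-one
Conditions: BnBr, K2CO3, Bu4NI (cat.), DMF, 70 °C
Reagents that add atoms: benzyl bromide, BrCc1ccccc1
Why: Williamson etherification under conditions forcing enough to break the hydrogen-bonded chelate; the aryl iodide is inert, and the benzyl group blocks the oxygen that would otherwise trap the later ketene.

Step 6
Reactants: 6 2-acetyl-6-(4-methoxyphenyl)-4H-pyran-4-one; 10 5,7-bis(benzyloxy)-2-[4-(benzyloxy)phenyl]-6-iodo-4H-chromen-4-one
Product: 11 2-{5,7-bis(benzyloxy)-2-[4-(benzyloxy)phenyl]-4-oxo-4H-chromen-6-yl}-1-[6-(4-methoxyphenyl)-4-oxo-4H-pyran-2-yl]ethan-1-one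
Conditions: Pd2(dba)3, XPhos, K3PO4, toluene, 90 °C
Reagents that add atoms: none
Why: Palladium-catalysed α-arylation of a methyl ketone; the bulky biaryl phosphine supports oxidative addition to the hindered iodide and reductive elimination of the aryl enolate. K3PO4 suffices for the acidified acetyl group and is mild towards the pyranone, and the size of the aryl group should prevent a second arylation.

Step 7
Reactants: 11 2-{5,7-bis(benzyloxy)-2-[4-(benzyloxy)phenyl]-4-oxo-4H-chromen-6-yl}-1-[6-(4-methoxyphenyl)-4-oxo-4H-pyran-2-yl]ethan-1-one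
Product: 12 2-{5,7-bis(benzyloxy)-2-[4-(benzyloxy)phenyl]-4-oxo-4H-chromen-6-yl}-2-diazo-1-[6-(4-methoxyphenyl)-4-oxo-4H-pyran-2-yl]ethan-1-one
Conditions: 4-acetamidobenzenesulfonyl azide, DBU, MeCN, 0 °C → rt
Reagents that add atoms: 4-acetamidobenzenesulfonyl azide, CC(=O)Nc1ccc(cc1)S(=O)(=O)N=[N+]=[N-]
Why: Regitz diazo transfer; the methylene between the carbonyl group and the aryl ring is acidic enough for DBU, so the enolate takes up N2 from the sulfonyl azide without prior activation.

Step 8
Reactants: 12 2-{5,7-bis(benzyloxy)-2-[4-(benzyloxy)phenyl]-4-oxo-4H-chromen-6-yl}-2-diazo-1-[6-(4-methoxyphenyl)-4-oxo-4H-pyran-2-yl]ethan-1-one; 13 (triisopropylsilyloxy)acetylene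
Product: 17 8-{5,7-bis(benzyloxy)-2-[4-(benzyloxy)phenyl]-4-oxo-4H-chromen-6-yl}-5-hydroxy-2-(4-methoxyphenyl)-7-[(triisopropylsilyl)oxy]-4H-chromen-4-one, via aryl(pyranonyl)ketene 14 (not isolated), via silyloxycyclobutenone 15 (not isolated), via dienylketene 16 (not isolated)
Conditions: 13 (3 equiv), 450 nm LEDs, degassed toluene, 25 °C; then 80 °C, no metal catalyst
Reagents that add atoms: none
Why: Proposed new method: blue light expels N2 from 12 and the pyranonyl group shifts from the carbonyl carbon to the diazo carbon (Wolff rearrangement, which also creates the C8–C8a bond, so the cascade makes four ring bonds in all) to give ketene 14; the nucleophilic CH carbon of 13 then adds to the ketene carbonyl carbon and the oxygen-bearing carbon closes onto the ketene α-carbon, so that the [2+2] adduct 15 has the silyloxy group at C3 (future C5–C6 and C7–C8 bonds). At 80 °C 15 opens by four-electron conrotatory cleavage of its C1–C4 bond to dienylketene 16, which closes ring A by a thermal six-electron disrotatory electrocyclization of the ketene carbon onto C3 of the pyranone (C4a–C5), and enolization of the cyclohexadienone, whose C4a hydrogen lies between two carbonyl groups, gives the chelated C5 phenol. The closest known reaction is the Danheiser benzannulation in its diazoketone form with silyloxyalkynes, established for vinyl, aryl and five-membered heteroaryl ketenes; new here is a 4-pyranone C2=C3 bond as the terminating two-electron component. That carbon is the β-carbon of an enol ether, so its bonding to the electrophilic ketene carbon is polarity-matched. No stereocentre is created: the quaternary carbon of 15 is lost on ring opening and the biaryl axis forms without control. The regiochemistry (oxygen at C7, hydrogen at C6) follows from the polarization of the ynol ether. Periselectivity is secured because the only other closure, onto C5 or C7 of unit 2, meets a benzyloxy-bearing carbon, cannot aromatize and reverts, while the isomer of 16 with the aryl group turned inward returns to 15 and is funnelled to the productive isomer. Metal catalysts are left out so that no metal carbene can insert into the benzylic C–H bonds of the ortho benzyloxy groups.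

Step 9
Reactants: 17 8-{5,7-bis(benzyloxy)-2-[4-(benzyloxy)phenyl]-4-oxo-4H-chromen-6-yl}-5-hydroxy-2-(4-methoxyphenyl)-7-[(triisopropylsilyl)oxy]-4H-chromen-4-one
Product: 18 8-{5,7-bis(benzyloxy)-2-[4-(benzyloxy)phenyl]-4-oxo-4H-chromen-6-yl}-5,7-dihydroxy-2-(4-methoxyphenyl)-4H-chromen-4-one
Conditions: Bu4NF, AcOH, THF, 0 °C → rt
Reagents that add atoms: none
Why: Fluoride-induced cleavage of an aryl silyl ether; acetic acid buffers the phenoxide, and the benzyl and methyl ethers are not affected.

Step 10
Reactants: 18 8-{5,7-bis(benzyloxy)-2-[4-(benzyloxy)phenyl]-4-oxo-4H-chromen-6-yl}-5,7-dihydroxy-2-(4-methoxyphenyl)-4H-chromen-4-one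
Product: 19 8-[5,7-dihydroxy-2-(4-hydroxyphenyl)-4-oxo-4H-chromen-6-yl]-5,7-dihydroxy-2-(4-methoxyphenyl)-4H-chromen-4-one (target)
Conditions: H2 (1 atm), 10% Pd/C, THF/MeOH, rt
Reagents that add atoms: none
Why: Catalytic hydrogenolysis of the three aryl benzyl ethers; the methyl ether is stable, and the C2=C3 bonds of the flavones, being part of vinylogous esters, should survive at ambient pressure and temperature.

## Compound list

1 | 1-(4-methoxyphenyl)butane-1,3-dione | COc1ccc(cc1)C(=O)CC(C)=O | starting material
2 | diethyl oxalate | CCOC(=O)C(=O)OCC | starting material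
3 | ethyl 6-(4-methoxyphenyl)-2,4,6-trioxohexanoate | CCOC(=O)C(=O)CC(=O)CC(=O)c1ccc(OC)cc1 | intermediate (not isolated)
4 | ethyl 6-(4-methoxyphenyl)-4-oxo-4H-pyran-2-carboxylate | CCOC(=O)c1cc(=O)cc(o1)-c1ccc(OC)cc1 | intermediate
5 | N-methoxy-6-(4-methoxyphenyl)-N-methyl-4-oxo-4H-pyran-2-carboxamide | CON(C)C(=O)c1cc(=O)cc(o1)-c1ccc(OC)cc1 | intermediate (not isolated)
6 | 2-acetyl-6-(4-methoxyphenyl)-4H-pyran-4-one | CC(=O)c1cc(=O)cc(o1)-c1ccc(OC)cc1 | intermediate
7 | apigenin | O=c1cc(-c2ccc(O)cc2)oc2cc(O)cc(O)c12 | starting material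
8 | 7-(benzyloxy)-2-[4-(benzyloxy)phenyl]-5-hydroxy-4H-chromen-4-one | O=c1cc(-c2ccc(OCc3ccccc3)cc2)oc2cc(OCc3ccccc3)cc(O)c12 | intermediate
9 | 7-(benzyloxy)-2-[4-(benzyloxy)phenyl]-5-hydroxy-6-iodo-4H-chromen-4-one | O=c1cc(-c2ccc(OCc3ccccc3)cc2)oc2cc(OCc3ccccc3)c(I)c(O)c12 | intermediate
10 | 5,7-bis(benzyloxy)-2-[4-(benzyloxy)phenyl]-6-iodo-4H-chromen-4-one | O=c1cc(-c2ccc(OCc3ccccc3)cc2)oc2cc(OCc3ccccc3)c(I)c(OCc3ccccc3)c12 | intermediate
11 | 2-{5,7-bis(benzyloxy)-2-[4-(benzyloxy)phenyl]-4-oxo-4H-chromen-6-yl}-1-[6-(4-methoxyphenyl)-4-oxo-4H-pyran-2-yl]ethan-1-one | COc1ccc(-c2cc(=O)cc(C(=O)Cc3c(OCc4ccccc4)cc4oc(-c5ccc(OCc6ccccc6)cc5)cc(=O)c4c3OCc3ccccc3)o2)cc1 | intermediate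
12 | 2-{5,7-bis(benzyloxy)-2-[4-(benzyloxy)phenyl]-4-oxo-4H-chromen-6-yl}-2-diazo-1-[6-(4-methoxyphenyl)-4-oxo-4H-pyran-2-yl]ethan-1-one | COc1ccc(-c2cc(=O)cc(C(=O)C(=[N+]=[N-])c3c(OCc4ccccc4)cc4oc(-c5ccc(OCc6ccccc6)cc5)cc(=O)c4c3OCc3ccccc3)o2)cc1 | intermediate
13 | (triisopropylsilyloxy)acetylene | C#CO[Si](C(C)C)(C(C)C)C(C)C | starting material
14 | {5,7-bis(benzyloxy)-2-[4-(benzyloxy)phenyl]-4-oxo-4H-chromen-6-yl}[6-(4-methoxyphenyl)-4-oxo-4H-pyran-2-yl]ketene | O=C=C(c1cc(=O)cc(-c2ccc(OC)cc2)o1)c1c(OCc2ccccc2)cc2oc(-c3ccc(OCc4ccccc4)cc3)cc(=O)c2c1OCc1ccccc1 | intermediate (not isolated)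
15 | 4-{5,7-bis(benzyloxy)-2-[4-(benzyloxy)phenyl]-4-oxo-4H-chromen-6-yl}-4-[6-(4-methoxyphenyl)-4-oxo-4H-pyran-2-yl]-3-[(triisopropylsilyl)oxy]cyclobut-2-en-1-one (racemic) | O=C1C=C(O[Si](C(C)C)(C(C)C)C(C)C)C1(c2cc(=O)cc(-c3ccc(OC)cc3)o2)c2c(OCc3ccccc3)cc3oc(-c4ccc(OCc5ccccc5)cc4)cc(=O)c3c2OCc2ccccc2 | intermediate (not isolated)
16 | 4-{5,7-bis(benzyloxy)-2-[4-(benzyloxy)phenyl]-4-oxo-4H-chromen-6-yl}-4-[6-(4-methoxyphenyl)-4-oxo-4H-pyran-2-yl]-3-[(triisopropylsilyl)oxy]buta-1,3-dien-1-one, pyranonyl group cis to the ketene carbon | O=C=C/C(O[Si](C(C)C)(C(C)C)C(C)C)=C(\c1cc(=O)cc(-c2ccc(OC)cc2)o1)c1c(OCc2ccccc2)cc2oc(-c3ccc(OCc4ccccc4)cc3)cc(=O)c2c1OCc1ccccc1 | intermediate (not isolated)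
17 | 8-{5,7-bis(benzyloxy)-2-[4-(benzyloxy)phenyl]-4-oxo-4H-chromen-6-yl}-5-hydroxy-2-(4-methoxyphenyl)-7-[(triisopropylsilyl)oxy]-4H-chromen-4-one | COc1ccc(-c2cc(=O)c3c(O)cc(O[Si](C(C)C)(C(C)C)C(C)C)c(-c4c(OCc5ccccc5)cc5oc(-c6ccc(OCc7ccccc7)cc6)cc(=O)c5c4OCc4ccccc4)c3o2)cc1 | intermediate
18 | 8-{5,7-bis(benzyloxy)-2-[4-(benzyloxy)phenyl]-4-oxo-4H-chromen-6-yl}-5,7-dihydroxy-2-(4-methoxyphenyl)-4H-chromen-4-one | COc1ccc(-c2cc(=O)c3c(O)cc(O)c(-c4c(OCc5ccccc5)cc5oc(-c6ccc(OCc7ccccc7)cc6)cc(=O)c5c4OCc4ccccc4)c3o2)cc1 | intermediate
19 | 8-[5,7-dihydroxy-2-(4-hydroxyphenyl)-4-oxo-4H-chromen-6-yl]-5,7-dihydroxy-2-(4-methoxyphenyl)-4H-chromen-4-one (CNP0310322.0) | COc1ccc(-c2cc(=O)c3c(O)cc(O)c(-c4c(O)cc5oc(-c6ccc(O)cc6)cc(=O)c5c4O)c3o2)cc1 | target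

## Step count and risk

Total step count: 10. Longest linear sequence: 8 steps (steps 3 to 10, from 7). The pyranone branch (steps 1 and 2) joins at step 6.

Least certain steps:

Step 8 (key step). Three things may go wrong.
- The Wolff shift of the electron-poor pyranonyl group may be slow, leaving time for the keto carbene to insert into a benzylic C–H bond of a neighbouring benzyloxy group.
- The [2+2] addition of the hindered, doubly substituted ketene to the ynol ether may be slow, so that the ketene is lost to dimerization or to attack by an ether oxygen.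
- The six-electron closure onto a pyranone double bond has no precedent, so the cascade may stall at the cyclobutenone, which then decomposes on longer heating.

The fallback uses known chemistry, leaves the benzannulation and joins two finished flavones by Suzuki–Miyaura coupling of a hindered pair; it sets out from 10 and comes back to the route at 19. Purchased acacetin F1 is benzylated at both phenols (BnBr, K2CO3, DMF, 80 °C) to 5,7-di-O-benzylacacetin F2. With the 5-oxygen alkylated, iodination (N-iodosuccinimide, CF3CO2H, CH2Cl2) is directed to C8 and gives 8-iodo-5,7-di-O-benzylacacetin F3. Miyaura borylation (pinacolborane, Et3N, PdCl2(dppf), dioxane, 90 °C) gives 5,7-di-O-benzylacacetin 8-pinacolboronate F4. Coupling of F4 with 10 (Pd(OAc)2, SPhos, K3PO4, toluene/H2O, 100 °C) gives the penta-O-benzyl biflavone F5 (the same compound as A8), and hydrogenolysis under the conditions of step 10 gives 19.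

Step 6. The hindered, electron-rich iodide may undergo reductive loss of iodine faster than coupling, and the enolate of the acyl pyranone may self-condense or open a pyranone ring. The fallback replaces the ketone enolate by a zinc ester enolate and builds the ketone by acylation; it sets out from 10 and 4 and comes back at 11. Iodide 10 is coupled with the Reformatsky reagent BrZnCH2CO2tBu (Pd2(dba)3, XPhos, THF, 60 °C) to give tert-butyl {5,7-bis(benzyloxy)-2-[4-(benzyloxy)phenyl]-4-oxo-4H-chromen-6-yl}acetate F6. Its lithium enolate (LiN(SiMe3)2, 2 equiv, THF, −78 °C) is acylated by 4 in a crossed Claisen condensation to the β-keto ester F7. CF3CO2H in CH2Cl2 then removes the tert-butyl group and the carboxyl group to give 11.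

Step 7. Diazo transfer to a methylene shielded by a di-ortho-substituted aryl group may be slow, and prolonged exposure to DBU may lead to cleavage of the acyl–carbon bond or to addition at a pyranone. The fallback installs the diazo group before the aryl group; it sets out from 6 and 10 and comes back at 12. Ketone 6 is converted into its trifluoroacetyl derivative F8 (LiN(SiMe3)2, CF3CO2CH2CF3, THF, −78 °C). Detrifluoroacetylative diazo transfer (4-acetamidobenzenesulfonyl azide, Et3N, H2O, MeCN) gives the terminal diazoketone F9. Palladium-catalysed C–H arylation of the acyldiazomethane F9 with 10 (Pd(PPh3)4, Ag2CO3, Et3N, toluene, rt) gives 12 directly, so that 11 is bypassed.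

Step 2. The Grignard reagent may add to the C4 carbonyl or to a conjugate position of the pyranone instead of the amide, or the magnesium amide may add to the ring. The fallback avoids hard organometallic reagents; it sets out from 4 and comes back at 6. Ester 4 is condensed with the lithium enolate of tert-butyl acetate (LiN(iPr)2, THF, −78 °C, crossed Claisen condensation) to tert-butyl 3-[6-(4-methoxyphenyl)-4-oxo-4H-pyran-2-yl]-3-oxopropanoate F10. CF3CO2H in CH2Cl2 then cleaves the ester and the acid loses CO2 to give 6.

## Further compounds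

F1 | step 8 | acacetin (purchased) | COc1ccc(cc1)-c1cc(=O)c2c(O)cc(O)cc2o1
F2 | step 8 | 5,7-bis(benzyloxy)-2-(4-methoxyphenyl)-4H-chromen-4-one | COc1ccc(cc1)-c1cc(=O)c2c(OCc3ccccc3)cc(OCc3ccccc3)cc2o1
F3 | step 8 | 5,7-bis(benzyloxy)-8-iodo-2-(4-methoxyphenyl)-4H-chromen-4-one | COc1ccc(cc1)-c1cc(=O)c2c(OCc3ccccc3)cc(OCc3ccccc3)c(I)c2o1
F4 | step 8 | 5,7-bis(benzyloxy)-2-(4-methoxyphenyl)-8-(4,4,5,5-tetramethyl-1,3,2-dioxaborolan-2-yl)-4H-chromen-4-one | COc1ccc(cc1)-c1cc(=O)c2c(OCc3ccccc3)cc(OCc3ccccc3)c(B3OC(C)(C)C(C)(C)O3)c2o1
F5 | step 8 | 5,7-bis(benzyloxy)-8-{5,7-bis(benzyloxy)-2-[4-(benzyloxy)phenyl]-4-oxo-4H-chromen-6-yl}-2-(4-methoxyphenyl)-4H-chromen-4-one | COc1ccc(-c2cc(=O)c3c(OCc4ccccc4)cc(OCc4ccccc4)c(-c4c(OCc5ccccc5)cc5oc(-c6ccc(OCc7ccccc7)cc6)cc(=O)c5c4OCc4ccccc4)c3o2)cc1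
F6 | step 6 | tert-butyl {5,7-bis(benzyloxy)-2-[4-(benzyloxy)phenyl]-4-oxo-4H-chromen-6-yl}acetate | CC(C)(C)OC(=O)Cc1c(OCc2ccccc2)cc2oc(-c3ccc(OCc4ccccc4)cc3)cc(=O)c2c1OCc1ccccc1
F7 | step 6 | tert-butyl 2-{5,7-bis(benzyloxy)-2-[4-(benzyloxy)phenyl]-4-oxo-4H-chromen-6-yl}-3-[6-(4-methoxyphenyl)-4-oxo-4H-pyran-2-yl]-3-oxopropanoate (racemic) | CC(C)(C)OC(=O)C(C(=O)c1cc(=O)cc(-c2ccc(OC)cc2)o1)c1c(OCc2ccccc2)cc2oc(-c3ccc(OCc4ccccc4)cc3)cc(=O)c2c1OCc1ccccc1
F8 | step 7 | 4,4,4-trifluoro-1-[6-(4-methoxyphenyl)-4-oxo-4H-pyran-2-yl]butane-1,3-dione | COc1ccc(cc1)-c1cc(=O)cc(o1)C(=O)CC(=O)C(F)(F)F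
F9 | step 7 | 2-(2-diazoacetyl)-6-(4-methoxyphenyl)-4H-pyran-4-one | COc1ccc(cc1)-c1cc(=O)cc(o1)C(=O)C=[N+]=[N-]
F10 | step 2 | tert-butyl 3-[6-(4-methoxyphenyl)-4-oxo-4H-pyran-2-yl]-3-oxopropanoate | CC(C)(C)OC(=O)CC(=O)c1cc(=O)cc(-c2ccc(OC)cc2)o1
A1 | alternative 1 | 2-acetyl-6-{3-acetyl-2,6-bis(benzyloxy)-4-[(4-benzyloxybenzoyl)oxy]phenyl}-3,5-bis(benzyloxy)phenyl 4-methoxybenzoate | CC(=O)c1c(OC(=O)c2ccc(OC)cc2)c(-c2c(OCc3ccccc3)cc(OC(=O)c3ccc(OCc4ccccc4)cc3)c(C(C)=O)c2OCc2ccccc2)c(OCc2ccccc2)cc1OCc1ccccc1
A2 | alternative 1 | biaryl bis(1,3-diketone) with one free phenol ortho to each diketone | COc1ccc(C(=O)CC(=O)c2c(O)c(-c3c(OCc4ccccc4)cc(O)c(C(=O)CC(=O)c4ccc(OCc5ccccc5)cc4)c3OCc3ccccc3)c(OCc3ccccc3)cc2OCc2ccccc2)cc1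
A3 | alternative 2 | methyl 6-[4-(benzyloxy)phenyl]-2-methyl-4-oxo-4H-pyran-3-carboxylate | COC(=O)c1c(C)oc(cc1=O)-c1ccc(OCc2ccccc2)cc1
A4 | alternative 2 | methyl 2-[5,7-bis(benzyloxy)-2-(4-methoxyphenyl)-4-oxo-4H-chromen-8-yl]acetate | COC(=O)Cc1c(OCc2ccccc2)cc(OCc2ccccc2)c2c(=O)cc(oc12)-c1ccc(OC)cc1
A5 | alternative 2 | 5,7-bis(benzyloxy)-8-{2-[4-(benzyloxy)phenyl]-5,7-dihydroxy-4-oxo-4H-chromen-6-yl}-2-(4-methoxyphenyl)-4H-chromen-4-one | COc1ccc(-c2cc(=O)c3c(OCc4ccccc4)cc(OCc4ccccc4)c(-c4c(O)cc5oc(-c6ccc(OCc7ccccc7)cc6)cc(=O)c5c4O)c3o2)cc1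
A6 | alternative 3 | 5,7-bis(benzyloxy)-8-[2,6-bis(benzyloxy)-4-hydroxy-3-iodophenyl]-2-(4-methoxyphenyl)-4H-chromen-4-one | COc1ccc(-c2cc(=O)c3c(OCc4ccccc4)cc(OCc4ccccc4)c(-c4c(OCc5ccccc5)cc(O)c(I)c4OCc4ccccc4)c3o2)cc1
A7 | alternative 3 | 1-(benzyloxy)-4-ethynylbenzene | C#Cc1ccc(OCc2ccccc2)cc1
A8 | alternative 3 | 5,7-bis(benzyloxy)-8-{5,7-bis(benzyloxy)-2-[4-(benzyloxy)phenyl]-4-oxo-4H-chromen-6-yl}-2-(4-methoxyphenyl)-4H-chromen-4-one | COc1ccc(-c2cc(=O)c3c(OCc4ccccc4)cc(OCc4ccccc4)c(-c4c(OCc5ccccc5)cc5oc(-c6ccc(OCc7ccccc7)cc6)cc(=O)c5c4OCc4ccccc4)c3o2)cc1
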